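Removing the two angelates, the C7 and C9 hydroxyls, the C1 carbonyl oxygen and the hydrogens added across C2=C3 leaves α-longipinene, and everything rests on making that hydrocarbon in one stroke. Its cyclobutane (C4–C5–C11–C10), six-membered ring (C1–C2–C3–C4–C5–C11) and seven-membered ring (C5–C6–C7–C8–C9–C10–C11) are an unrearranged farnesyl chain tied together by only three extra bonds, C5–C6, C5–C11 and C4–C10. A longipinene-forming sesquiterpene cyclase makes these bonds, all three rings and the stereocentres C4, C5, C10 and C11 in a single cationic cascade. The precursor is acyclic, achiral (2E,6E)-farnesyl diphosphate, two steps from farnesol.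

Key step: step 3

Numbering and faces: longipinane numbering is used (C1 C=O, C2 CH2, C3 CHMe, cyclobutane C4–C5–C11–C10 with C11 next to C1 and C10 methyl-bearing, C6 CMe2, C7 and C9 the ester carbons, C8 between them). The face of the C1–C2–C3 bridge that lies under the C10 methyl is called the methyl face. The opposite face, flanked by C5–H, is the open face. In 13 the C3 methyl stands on the open face, so the C3 hydrogen has to be delivered on the methyl face.

Assumption: conifer-type cyclases are taken to produce the (1R,2S,7R,8R) enantiomer of α-longipinene, which carries the C4, C5, C10 and C11 configuration of the target; this is to be confirmed on 5 by enantioselective GC and the sign of rotation before material is carried on.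

Step 1
Reactants: 1 (2E,6E)-farnesol
Product: 2 (2E,6E)-farnesyl bromide
Conditions: PBr3 (0.4 equiv), Et2O, −10 to 0 °C; aq NaHCO3 wash, used without chromatography
Reagents that add atoms: phosphorus tribromide, BrP(Br)Br
Why: PBr3 activates the primary allylic hydroxyl and bromide displaces it in an SN2 reaction, which at or below 0 °C leaves the 2E and 6E alkenes unchanged and avoids allylic transposition.

Step 2
Reactants: 2 (2E,6E)-farnesyl bromide
Product: 3 (2E,6E)-farnesyl diphosphate (triammonium salt)
Conditions: (n-Bu4N)3HP2O7 (2 equiv), MeCN, 23 °C; Dowex 50WX8 (NH4+ form), aq NH4HCO3/i-PrOH; cellulose chromatography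
Reagents that add atoms: tris(tetrabutylammonium) hydrogen diphosphate, CCCC[N+](CCCC)(CCCC)CCCC.CCCC[N+](CCCC)(CCCC)CCCC.CCCC[N+](CCCC)(CCCC)CCCC.OP(=O)([O-])OP(=O)([O-])[O-]
Why: The MeCN-soluble diphosphate salt acts as an oxygen nucleophile in a direct SN2 displacement of the primary allylic bromide, the standard allylic diphosphorylation, and cation exchange gives the water-soluble salt that the enzyme accepts.

Step 3
Reactants: 3 (2E,6E)-farnesyl diphosphate
Product: 5 (1R,2S,7R,8R)-α-longipinene, via nerolidyl diphosphate 4 (not isolated)
Conditions: recombinant α-longipinene synthase (EC 4.2.3.80 activity; conifer γ-humulene/longifolene synthase scaffold, active-site variant chosen for 5), MgCl2 (10 mM), HEPES pH 7.5, DTT, 10% glycerol, pentane overlay, 30 °C; AgNO3-impregnated silica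
Reagents that add atoms: none
Why: Magnesium-assisted loss of diphosphate, its return at C3 to give 4 and re-ionization furnish the cisoid allyl cation, whose terminus C5 is attacked by the C6=C7 alkene at C6 (11-endo macrocyclization); because this leaves charge on secondary C7 against the Markovnikov preference, it is coupled to a 1,3-hydride shift from C5 to C7 that moves the charge into the C5–C4–C3 allyl system. Transannular attack of the C10=C11 alkene on C5 (C5–C11; 6-exo for the ring C1–C2–C3–C4–C5–C11, 7-endo for the ring C5–C6–C7–C8–C9–C10–C11) gives the tertiary himachalyl cation at C10, the remaining C3=C4 alkene captures it through C4 (C4–C10, 4-exo, cyclobutane C4–C5–C11–C10) to put the charge on tertiary C3, and loss of a C2 proton gives 5. The closest known reaction type is the ionization-initiated (class one) sesquiterpene synthase cyclization of farnesyl diphosphate, for which longifolene, himachalenes and α-longipinene are documented products of conifer enzymes and their active-site variants. C5 and C11 are set in the second closure by the faces of the allyl cation and of the E-configured C10=C11 alkene that the chiral pocket holds together, and C10 and C4 follow because the tethered alkene can reach only one face of the C10 cation, the 1,3-bridged cyclobutane allowing no other fusion. The step needs pathway selectivity (C4–C10 closure in preference to C3–C10 closure toward longifolene, to himachalene-forming proton loss and to exocyclic proton loss) and one absolute fold; the substrate contributes three trisubstituted alkenes spaced so that the last two closures end on tertiary carbons, and the pocket contour with the bound diphosphate as base supplies the rest.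

Step 4
Reactants: 5 (1R,2S,7R,8R)-α-longipinene
Product: 7 (4R,5S,10R,11R)-longipin-2-en-1-one, via allylic tert-butyl peroxide 6 (not isolated)
Conditions: Rh2(cap)4 (cap = caprolactamate, 1 mol %), t-BuOOH (5 equiv, in decane), K2CO3 (0.5 equiv), CH2Cl2, 23 °C
Reagents that add atoms: tert-butyl hydroperoxide, CC(C)(C)OO
Why: Dirhodium-catalysed generation of tert-butylperoxyl radicals effects allylic C–H oxidation at C1, the only ring methylene whose C–H bonds overlap with the C2=C3 π system (C4–H is a bridgehead bond close to the nodal plane and the vinylic methyl is primary), and 6 collapses to the enone by Kornblum–DeLaMare fragmentation just as α-pinene gives verbenone, with no stereocentre formed or touched.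

Step 5
Reactants: 7 (4R,5S,10R,11R)-longipin-2-en-1-one
Product: 8 (3R,4S,5S,10R,11R)-longipinan-1-one
Conditions: ene-reductase (old-yellow-enzyme family, variant picked by screening for the 3R product), NADP+ (cat), glucose dehydrogenase, D-glucose, K2HPO4/KH2PO4 buffer pH 7.0, 5% DMSO, 30 °C
Reagents that add atoms: none
Why: Flavin-dependent asymmetric reduction of an activated alkene passes hydride from the reduced flavin to C3 and a proton from the active-site tyrosine to C2 in an anti addition, a reaction known for β-methyl cyclic and bicyclic enones, and the new stereocentre C3 (R) is set by the enzyme, which must bind 7 in the pose that turns the methyl face to the flavin, since any reagent under substrate control (H2 on Pd, copper hydrides) would add to the open face and give the C3 epimer.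

Step 6
Reactants: 8 (3R,4S,5S,10R,11R)-longipinan-1-one
Product: 9 (3R,4S,5S,9R,10R,11R)-9-hydroxylongipinan-1-one
Conditions: CYP102A1 variant A (active-site library screened on 8, cell-free extract), air, NADP+ (cat), glucose dehydrogenase, D-glucose, catalase, K2HPO4/KH2PO4 buffer pH 8.0, 2% DMSO, 25 °C
Reagents that add atoms: dioxygen, O=O
Why: Cytochrome P450 hydroxylation by hydrogen abstraction and oxygen rebound replaces one hydrogen of an unactivated methylene with retention, a reaction well established for sesquiterpenoid ketones with CYP102A1 variants, and both the site (C9 over C8, C7 and C2) and the new stereocentre C9 (R, hydroxyl cis to the C10 methyl) are fixed by the orientation in which the selected pocket holds 8 above the heme, the C1 ketone being inert.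

Step 7
Reactants: 9 (3R,4S,5S,9R,10R,11R)-9-hydroxylongipinan-1-one
Product: 10 (3R,4S,5S,7R,9R,10R,11R)-7,9-dihydroxylongipinan-1-one
Conditions: CYP102A1 variant B (library screened on 9, cell-free extract), air, NADP+ (cat), glucose dehydrogenase, D-glucose, catalase, K2HPO4/KH2PO4 buffer pH 8.0, 2% DMSO, 25 °C
Reagents that add atoms: dioxygen, O=O
Why: The same abstraction and rebound mechanism, run with a second variant selected on 9 so that C7 lies nearest the heme iron, inserts oxygen with retention and sets C7 (R, hydroxyl trans to the C9 hydroxyl across the seven-membered ring) under enzyme control, the choice of binding pose also keeping the C9 carbinol hydrogen away from the oxidant.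

Step 8
Reactants: 10 (3R,4S,5S,7R,9R,10R,11R)-7,9-dihydroxylongipinan-1-one; 11 angelic acid
Product: 13 7β,9α-diangeloyloxylongipinan-1-one (target), via angelic 2,4,6-trichlorobenzoic anhydride 12 (not isolated)
Conditions: 11 (6 equiv), 2,4,6-trichlorobenzoyl chloride (6 equiv), Et3N (6 equiv), toluene, 23 °C; then 10, 80 °C, no DMAP
Reagents that add atoms: angelic acid (11), C/C=C(/C)C(=O)O
Why: Yamaguchi-type mixed-anhydride esterification run without a nucleophilic catalyst acylates both hindered secondary hydroxyls at the unshielded angeloyl carbonyl of 12, leaving out DMAP avoids the conjugate addition and elimination that would turn the Z-configured angelate into the E-configured tiglate, and the C7–O and C9–O bonds are not broken so both configurations are retained.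

Compound list
1 | (2E,6E)-farnesol | CC(C)=CCC/C(C)=C/CC/C(C)=C/CO | starting material
2 | (2E,6E)-farnesyl bromide | CC(C)=CCC/C(C)=C/CC/C(C)=C/CBr | intermediate
3 | (2E,6E)-farnesyl diphosphate, handled as its triammonium salt, drawn as the free acid | CC(C)=CCC/C(C)=C/CC/C(C)=C/COP(=O)(O)OP(=O)(O)O | intermediate
4 | (6E)-nerolidyl diphosphate, enzyme-bound tertiary allylic isomer of 3; its C3 configuration is fixed by the enzyme and erased on re-ionization | C=CC(C)(CC/C=C(\C)CCC=C(C)C)OP(=O)(O)OP(=O)(O)O | intermediate
5 | α-longipinene, (4R,5R,10S,11R)-longipin-2-ene, equal to (1R,2S,7R,8R)-2,6,6,9-tetramethyltricyclo[5.4.0.0(2,8)]undec-9-ene | C1CC[C@]2(C)[C@@H]3[C@@H]([C@H]2CC=C3C)C1(C)C | intermediate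
6 | 1-(tert-butylperoxy)longipin-2-ene, peroxy group on the open face | C1CC[C@]2(C)[C@@H]3[C@@H]([C@H]2[C@@H](OOC(C)(C)C)C=C3C)C1(C)C | intermediate
7 | (4R,5S,10R,11R)-longipin-2-en-1-one | C1CC[C@]2(C)[C@@H]3[C@@H]([C@H]2C(=O)C=C3C)C1(C)C | intermediate
8 | (3R,4S,5S,10R,11R)-longipinan-1-one, C3 methyl on the open face | C1CC[C@]2(C)[C@@H]3[C@@H]([C@H]2C(=O)C[C@H]3C)C1(C)C | intermediate
9 | (3R,4S,5S,9R,10R,11R)-9-hydroxylongipinan-1-one (9α-OH, cis to the C10 methyl) | C1C[C@@H](O)[C@]2(C)[C@@H]3[C@@H]([C@H]2C(=O)C[C@H]3C)C1(C)C | intermediate
10 | (3R,4S,5S,7R,9R,10R,11R)-7,9-dihydroxylongipinan-1-one (7β,9α-diol, hydroxyls trans) | O[C@@H]1C[C@@H](O)[C@]2(C)[C@@H]3[C@@H]([C@H]2C(=O)C[C@H]3C)C1(C)C | intermediate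
11 | angelic acid, (Z)-2-methylbut-2-enoic acid | C/C=C(/C)C(=O)O | starting material
12 | angelic 2,4,6-trichlorobenzoic anhydride | C/C=C(/C)C(=O)OC(=O)c1c(Cl)cc(Cl)cc1Cl | intermediate
13 | (3R,4S,5S,7R,9R,10R,11R)-7,9-bis[(Z)-2-methylbut-2-enoyloxy]longipinan-1-one, CNP0283599.1 | C/C=C(/C)C(=O)O[C@@H]1C[C@@H](OC(=O)/C(C)=C\C)[C@]2(C)[C@@H]3[C@@H]([C@H]2C(=O)C[C@H]3C)C1(C)C | target

Total step count: 8. Longest linear sequence: 8 steps (1 to 13); 11 enters in step 8.

The cyclization itself rests on a documented enzyme activity. The three steps below depend on finding a biocatalyst whose selectivity has not yet been established on this skeleton.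

Step 6 (C9 hydroxylation). What may go wrong: oxygen insertion at the more exposed C8 methylene or at a methyl group, or cofactor consumption uncoupled from product formation. The fallback sets out from 8 and comes back at 9. Instead of reshaping a bacterial enzyme, the dedicated plant oxidase is sought. Root transcriptomes of Stevia species that accumulate longipinane esters are mined for CYP71-clan P450 genes co-expressed with the sesquiterpene synthase. Candidates are expressed with a plant cytochrome P450 reductase in Saccharomyces cerevisiae, and 8 is fed to the cultures. No compound outside the list arises (entry F0).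

Step 7 (C7 hydroxylation). What may go wrong: oxidation of the C9 carbinol to a ketone, attack at C8, or weak binding of the more polar substrate. The fallback sets out from 9 and comes back at 10, and it uses substrate engineering with a removable anchor.
- Acylation of 9 at O9 with 4-[(dimethylamino)methyl]benzoyl chloride (Et3N, DMAP, CH2Cl2) gives the 9α-anchor ester F1.
- A P450 macrolide hydroxylase (taken from a panel screened for the 7R alcohol, and fused to a reductase domain) binds a protonated dimethylamino group by a salt bridge and oxidizes the C–H bond held at a set distance from it. It should convert this ester into the 7β-hydroxy anchor ester F2. The linker length is the variable to tune.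
- KOH in MeOH at 50 °C then cleaves the anchor and gives 10.

Step 5 (C3 by ene-reductase). What may go wrong: no turnover of a bridged, β,β-disubstituted enone, or hydride transfer to the open face and hence poor or inverted facial selectivity. The fallback sets out from 7 and comes back at 8. It brings the hydrogen to the methyl face intramolecularly by an allylic diazene rearrangement.
- Condensation of 7 with TsNHNH2 (EtOH, cat AcOH, reflux) gives longipin-2-en-1-one tosylhydrazone F3.
- Catecholborane (CHCl3, −10 °C) reduces the C=N bond from the open face, which places nitrogen on the methyl face. NaOAc·3H2O at reflux then expels sulfinate to give the C1 allylic diazene F4.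
- This diazene loses N2 in a suprafacial retro-ene reaction that hands its hydrogen to C3 on the methyl face and moves the alkene to C1=C2, giving (3R)-longipin-1-ene F5.
- Hydroboration with 9-BBN (THF, 60 °C) should occur on the open face with boron at C1, the alkene carbon remote from the C3 methyl that now stands on that face, giving the C1 borane F6.
- NaOH/H2O2 gives (1S,3R)-longipinan-1-ol F7, with any C2 regioisomer removed by chromatography. Dess–Martin periodinane then gives 8.

Further compounds
F0 | step 6 | none | none
F1 | step 7 | 9α-{4-[(dimethylamino)methyl]benzoyloxy}longipinan-1-one (9α-anchor ester) | C1C[C@@H](OC(=O)c4ccc(CN(C)C)cc4)[C@]2(C)[C@@H]3[C@@H]([C@H]2C(=O)C[C@H]3C)C1(C)C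
F2 | step 7 | 9α-{4-[(dimethylamino)methyl]benzoyloxy}-7β-hydroxylongipinan-1-one (7β-hydroxy anchor ester) | O[C@@H]1C[C@@H](OC(=O)c4ccc(CN(C)C)cc4)[C@]2(C)[C@@H]3[C@@H]([C@H]2C(=O)C[C@H]3C)C1(C)C
F3 | step 5 | longipin-2-en-1-one tosylhydrazone (C=N geometry immaterial) | C1CC[C@]2(C)[C@@H]3[C@@H]([C@H]2C(=NNS(=O)(=O)c4ccc(C)cc4)C=C3C)C1(C)C
F4 | step 5 | C1 allylic diazene, 1-diazenyllongipin-2-ene with nitrogen on the methyl face | C1CC[C@]2(C)[C@@H]3[C@@H]([C@H]2[C@H](N=N)C=C3C)C1(C)C
F5 | step 5 | (3R)-longipin-1-ene | C1CC[C@]2(C)[C@@H]3[C@@H]([C@H]2C=C[C@H]3C)C1(C)C
F6 | step 5 | C1 borane, 9-[(3R)-longipinan-1-yl]-9-borabicyclo[3.3.1]nonane with boron on the open face | C1CC[C@]2(C)[C@@H]3[C@@H]([C@H]2[C@@H](B4C5CCCC4CCC5)C[C@H]3C)C1(C)C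
F7 | step 5 | (1S,3R)-longipinan-1-ol, hydroxyl on the open face | C1CC[C@]2(C)[C@@H]3[C@@H]([C@H]2[C@@H](O)C[C@H]3C)C1(C)C
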